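The readings come from a simulation with constants of no real substance; noise was put on by code.

I could not read 5 °C off any curve, since the red run and the blue run both stood colder.

| flask | Qe | temperature | remark | time |
|---|---|---|---|---|
| red | 6.7 mM | −25 °C | run made earlier |  |
| blue | 15 mM | −8 °C | run made earlier |  |
| winter | 10 mM | 5 °C |  | 40 h |
| midnight | 10 mM | −20 °C |  | 40 h |
| spring | 10 mM |  | at −20 °C until 30 h, from then on at 5 °C | 40 h |

- red (time / h: Ez / %, Qe / %): 48.0: 1.8, 96.8; 120: 3.0, 92.6; 192: 4.4, 88.8; 240: 5.1, 86.5
- blue (time / h: Ez / %, Qe / %): 12.0: 5.7, 85.9; 30.0: 10.9, 69.6; 60.0: 16.0, 53.3; 96.0: 18.4, 40.3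

(scatter of a reading: 0.3 percentage points)

- a reading or a percentage of Ez counts all its forms, free or not
- a reading of Qe is of its free form alone

* the best flask by amount of Ez, in percent of the Qe charged; "all alike" if 1.5 percentage points covers them all (winter / midnight / spring / all alike)
* amount of Ez at the end, in percent of the Qe charged, winter
* amount of Ez at the end, in percent of the Qe charged, midnight
* amount of Ez at the end, in percent of the Qe charged, spring

So I turned warm hours into blue hours. From the first reading of each run I took the Ez gained per hour over the mean [Qe] of that stretch, replacing the curve by its mean. That gave 0.00511 h⁻¹ in blue and 3.81 × 10⁻⁴ h⁻¹ in red, and using the charge in place of the mean would shift the blue figure by 7.05%. A straight line of ln rate against temperature through both gave the speed factor, the hours of blue that one hour of a flask is worth (a time–temperature shift factor): 7.28 at 5 °C and 0.160 at −20 °C. The two runs also differ in charge, so the line carries that too.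

Spring has two extreme versions. If its 10.0 h of warmth added nothing, it would end on the cold gain, 2.45%. If they kept the start rate, it would gain 37.2%. I expected the real flask below that second figure, because blue read 16.0% at 60.0 h, less than the 30.7% its start rate promised. Cold and warm stretches together, spring is worth 77.6 h of blue, and reading between the blue points gave me 17.2%. Midnight at the start rate gave me 3.27%. Winter is worth 291 h of blue, past the last reading at 96.0 h, so I had no figure for it.

The forecast named spring, with winter 10% (5% to 19%), midnight 3% (2% to 4.5%) and spring 16% (10% to 21%): “Spring gets only 10 warm hours, close to the peak, about 16%.” My spring figure stood a little above its number.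

The flasks gave winter 10.4%, midnight 2.42% and spring 16.7%, so spring came out best.

    Qe ⇌ Ek (K = 3.00, k = 0.00610 h⁻¹, Ea = 90.0 kJ mol⁻¹, ΔH = 25.0 kJ mol⁻¹)
    Qe ⇌ Ez (K = 0.620, k = 0.0450 h⁻¹, Ea = 100 kJ mol⁻¹, ΔH = −53.0 kJ mol⁻¹)
    Ez ⇌ Ek (k = 0.0680 h⁻¹, Ea = 92.0 kJ mol⁻¹)
    2 Qe → Zu (k = 0.800 M⁻¹ h⁻¹, Ea = 70.0 kJ mol⁻¹)
    Ez → Wa (k = 0.0370 h⁻¹, Ea = 83.0 kJ mol⁻¹)
    Qe + Ez ⇌ Jo, settled at all times (K = 32.0 M⁻¹, ΔH = −2.00 kJ mol⁻¹)
    (constants at 5 °C)

Spring had not come to rest at the end, with 56% of its charge still free Qe. At 400 h its Ez had sunk to 1.70%, while Wa had climbed from 3.77% to 63.2%. Midnight was moving the other way, to 16.3%; its 400 h are worth 64.0 h of blue, near the 60.0 h where blue read 16.0%.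

Winter read at 15 h is worth 109 h of blue, past the last reading, so the factor pointed to about 18.4%. The computed flask gave 16.7%.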